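## Retrosynthetic overview

- Atom labels follow the daucane skeleton: ring A (cyclopentene) is C1–C2–C3–C4–C5 and ring B (cycloheptene) is C1–C5–C6–C7–C8–C9–C10. C15 is the methyl on C1, C14 the CH2O carbon on C8, and the isopropyl group sits on C4.
- The route rests on one feature: the single stereocentre, quaternary ring-fusion carbon C1, carries methyl C15 and lies directly on the tetrasubstituted C4=C5 alkene of ring A. A cyclopropane C1–C15–C5 beside a C4 carbinol stores both, because cutting C5–C15 in the derived ketone leaves the C1 methyl and an enolate fixed at C4–C5.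
- Disconnections, latest first: the vanillate C–O bond; C8=C9 of ring B (aldol condensation of a C9/C14 dialdehyde); C4–isopropyl (coupling at an enol triflate); C5–C15 (reductive opening of a cyclopropyl ketone); C1–C15 and C5–C15 (hydroxyl-directed methylene transfer to an (S)-cyclopentenol).
- The cyclopentenol comes from cyclopentane-1,3-dione: reductive alkylation adds the C6–C7–C8–C14 arm, alkylative carbonyl transposition with tert-butyl acetate adds the C10–C9 arm, and an oxazaborolidine reduction sets the C4 carbinol.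
- Ring order: ring A is bought; the temporary cyclopropane is closed in step 9 and opened in step 11; ring B is closed in step 15.

Key step: step 9

Remark on the chemistry: the two primary hydroxyls carry different silyl groups (TIPS on the C14 arm, TBS on the C9 arm). This spectator change lets the C14 ether survive the acid of step 5 and keeps the two arms distinguishable for the ring-closure fallback.

## Route

Step 1
Reactants: 1 butane-1,4-diol
Product: 2 4-(triisopropylsilyloxy)butan-1-ol
Conditions: NaH (1.0 equiv), THF, 0 °C → rt; then TIPSCl (1.0 equiv)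
Reagents that add atoms: chlorotriisopropylsilane (TIPSCl), CC(C)[Si](Cl)(C(C)C)C(C)C
Why: Williamson-type O-silylation of the monosodium alkoxide, which is poorly soluble and forms only once per diol molecule, should stop at the mono ether.

Step 2
Reactants: 2 4-(triisopropylsilyloxy)butan-1-ol
Product: 3 4-(triisopropylsilyloxy)butanal
Conditions: TEMPO (cat.), PhI(OAc)2, CH2Cl2, rt
Reagents that add atoms: none
Why: TEMPO-catalysed oxoammonium oxidation with PhI(OAc)2 as terminal oxidant takes a primary alcohol to the aldehyde without over-oxidation and does not touch the silyl ether.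

Step 3
Reactants: 3 4-(triisopropylsilyloxy)butanal; 4 cyclopentane-1,3-dione
Product: 6 2-[4-(triisopropylsilyloxy)butyl]cyclopentane-1,3-dione, via alkylidene dione 5 (not isolated)
Conditions: L-proline (cat.), Hantzsch ester (diethyl 2,6-dimethyl-1,4-dihydropyridine-3,5-dicarboxylate), CH2Cl2, rt
Reagents that add atoms: none
Why: Three-component reductive alkylation, in which proline-catalysed Knoevenagel condensation gives the alkylidene dione 5 and the Hantzsch ester reduces it at once by conjugate hydride transfer, should give clean C-monoalkylation of the dione.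

Step 4
Reactants: 6 2-[4-(triisopropylsilyloxy)butyl]cyclopentane-1,3-dione
Product: 7 3-methoxy-2-[4-(triisopropylsilyloxy)butyl]cyclopent-2-en-1-one
Conditions: TMSCHN2, MeOH/toluene, 0 °C → rt
Reagents that add atoms: (trimethylsilyl)diazomethane, C[Si](C)(C)C=[N+]=[N-]
Why: O-Methylation of the acidic enol of the 1,3-dione by the diazoalkane gives the vinylogous ester under neutral conditions, and the symmetry of 6 allows only one product.

Step 5
Reactants: 7 3-methoxy-2-[4-(triisopropylsilyloxy)butyl]cyclopent-2-en-1-one; 8 tert-butyl acetate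
Product: 11 tert-butyl 2-{3-oxo-2-[4-(triisopropylsilyloxy)butyl]cyclopent-1-en-1-yl}acetate, via lithium enolate of tert-butyl acetate 9 (not isolated), via lithium alkoxide adduct 10 (not isolated)
Conditions: LiN(i-Pr)2, THF, −78 °C; add 7, −78 → −30 °C; then 1 M aq HCl, THF, 0 °C
Reagents that add atoms: water, O (source of the new ketone oxygen); lithium diisopropylamide, [Li]N(C(C)C)C(C)C (its lithium is held only in 9 and 10)
Why: Stork–Danheiser alkylative carbonyl transposition, in which the ester enolate 9 adds 1,2 to the vinylogous ester carbonyl and brief dilute acid hydrolyses the enol ether of 10 and eliminates the tertiary hydroxyl to give the transposed tetrasubstituted enone, with the tert-butyl ester and the TIPS ether stable to that acid.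

Step 6
Reactants: 11 tert-butyl 2-{3-oxo-2-[4-(triisopropylsilyloxy)butyl]cyclopent-1-en-1-yl}acetate
Product: 12 tert-butyl 2-{(3S)-3-hydroxy-2-[4-(triisopropylsilyloxy)butyl]cyclopent-1-en-1-yl}acetate
Conditions: (R)-2-methyl-CBS-oxazaborolidine (0.2 equiv), BH3·SMe2, THF, −20 °C; MeOH quench
Reagents that add atoms: none
Why: Corey–Bakshi–Shibata reduction, in which the ketone binds the oxazaborolidine with its α-substituted alkene arm as the large group and the ring CH2 as the small one, so that the (R)-catalyst should deliver hydride to the face that gives the (S)-carbinol at C4, while the ester is not reduced by borane at this temperature.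

Step 7
Reactants: 12 tert-butyl 2-{(3S)-3-hydroxy-2-[4-(triisopropylsilyloxy)butyl]cyclopent-1-en-1-yl}acetate
Product: 13 (1S)-3-(2-hydroxyethyl)-2-[4-(triisopropylsilyloxy)butyl]cyclopent-2-en-1-ol
Conditions: LiAlH4, THF, 0 °C → rt
Reagents that add atoms: none
Why: Hydride reduction of the ester with LiAlH4 gives the primary alcohol of the C10–C9 arm, and the C4 carbinol and the unconjugated tetrasubstituted alkene are not affected.

Step 8
Reactants: 13 (1S)-3-(2-hydroxyethyl)-2-[4-(triisopropylsilyloxy)butyl]cyclopent-2-en-1-ol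
Product: 14 (1S)-3-[2-(tert-butyldimethylsilyloxy)ethyl]-2-[4-(triisopropylsilyloxy)butyl]cyclopent-2-en-1-ol
Conditions: TBSCl (1.05 equiv), imidazole, CH2Cl2, −20 → 0 °C
Reagents that add atoms: tert-butylchlorodimethylsilane (TBSCl), CC(C)(C)[Si](C)(C)Cl
Why: Steric differentiation in silylation, since the primary hydroxyl reacts far faster with TBSCl than the secondary hydroxyl flanked by the substituted alkene, leaves the C4 hydroxyl as the only free, and thus the only directing, group.

Step 9
Reactants: 14 (1S)-3-[2-(tert-butyldimethylsilyloxy)ethyl]-2-[4-(triisopropylsilyloxy)butyl]cyclopent-2-en-1-ol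
Product: 16 (1R,2S,5S)-5-[2-(tert-butyldimethylsilyloxy)ethyl]-1-[4-(triisopropylsilyloxy)butyl]bicyclo[3.1.0]hexan-2-ol, via ethylzinc alkoxide 15 (not isolated)
Conditions: ZnEt2 (5 equiv), CH2I2 (10 equiv), CH2Cl2, −10 °C → rt; aq NH4Cl
Reagents that add atoms: diiodomethane, ICI; diethylzinc, CC[Zn]CC (its ethylzinc unit is held only in 15)
Why: ZnEt2 first deprotonates the C4 hydroxyl to the ethylzinc alkoxide 15, and the carbenoid EtZnCH2I, made in the flask from ZnEt2 and CH2I2, binds to that alkoxide and passes its methylene to the neighbouring C1=C5 alkene through the butterfly transition state of the Simmons–Smith reaction in its Furukawa form. The closest known reaction type is the hydroxyl-directed cyclopropanation of cyclic allylic alcohols, including 2,3-disubstituted cyclopent-2-en-1-ols with a tetrasubstituted alkene. The three-membered ring is closed by a concerted, stereospecific [2+1] methylene transfer that forms C1–C15 and C5–C15 in one event on one face. Both new stereocentres, C1 and C5, are controlled by the C4 carbinol, because the methylene can only arrive on the face that holds the zinc alkoxide, so C15 ends up cis to the hydroxyl and C1 takes the configuration that the target needs once C5–C15 is cut. The step needs facial selectivity and enough reactivity at a tetrasubstituted alkene; the first is secured by the rigid cyclopentenol and by the silyl caps on both primary hydroxyls, which leave the C4 alkoxide as the only directing group, and the second by the electron-rich alkene and the excess of electrophilic carbenoid.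

Step 10
Reactants: 16 (1R,2S,5S)-5-[2-(tert-butyldimethylsilyloxy)ethyl]-1-[4-(triisopropylsilyloxy)butyl]bicyclo[3.1.0]hexan-2-ol
Product: 17 (1R,5S)-5-[2-(tert-butyldimethylsilyloxy)ethyl]-1-[4-(triisopropylsilyloxy)butyl]bicyclo[3.1.0]hexan-2-one
Conditions: DMP, NaHCO3, CH2Cl2, 0 °C → rt
Reagents that add atoms: none
Why: Dess–Martin oxidation under bicarbonate buffer turns the secondary cyclopropyl carbinol into the ketone without the acid that could ionise it, and the stereocentres C1 and C5 are not involved.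

Step 11
Reactants: 17 (1R,5S)-5-[2-(tert-butyldimethylsilyloxy)ethyl]-1-[4-(triisopropylsilyloxy)butyl]bicyclo[3.1.0]hexan-2-one
Product: 19 (3R)-3-[2-(tert-butyldimethylsilyloxy)ethyl]-3-methyl-2-[4-(triisopropylsilyloxy)butyl]cyclopent-1-en-1-yl trifluoromethanesulfonate, via lithium enolate 18 (not isolated)
Conditions: Li (2.2 equiv), t-BuOH (1.0 equiv), NH3/THF, −78 °C; evaporate NH3; PhNTf2, THF, −78 °C → rt
Reagents that add atoms: N-phenylbis(trifluoromethanesulfonimide) (PhNTf2), O=S(=O)(N(c1ccccc1)S(=O)(=O)C(F)(F)F)C(F)(F)F; lithium, [Li] (held only in 18)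
Why: Dissolving-metal reduction of a cyclopropyl ketone followed by enolate O-triflation, in which the ketyl cleaves the C5–C15 bond (the bond that overlaps with the carbonyl π system and gives a primary carbanion, unlike the ring-fusion C1–C5 bond), tert-butanol protonates C15 to the C1 methyl, and the regiodefined C4–C5 enolate 18 is trapped on oxygen by PhNTf2, with C1 keeping its configuration.

Step 12
Reactants: 19 (3R)-3-[2-(tert-butyldimethylsilyloxy)ethyl]-3-methyl-2-[4-(triisopropylsilyloxy)butyl]cyclopent-1-en-1-yl trifluoromethanesulfonate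
Product: 20 tert-butyl(dimethyl){2-[(1R)-1-methyl-3-(propan-2-yl)-2-[4-(triisopropylsilyloxy)butyl]cyclopent-2-en-1-yl]ethoxy}silane
Conditions: i-PrZnBr, Pd(OAc)2 (cat.), CPhos (cat.), THF/toluene, rt
Reagents that add atoms: isopropylzinc bromide, CC(C)[Zn]Br
Why: Negishi coupling of the alkenyl triflate with a secondary alkylzinc halide, for which the bulky biaryl dialkylphosphine makes reductive elimination faster than β-hydride elimination, should install the isopropyl group at C4 without isomerisation to n-propyl and without moving the alkene.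

Step 13
Reactants: 20 tert-butyl(dimethyl){2-[(1R)-1-methyl-3-(propan-2-yl)-2-[4-(triisopropylsilyloxy)butyl]cyclopent-2-en-1-yl]ethoxy}silane
Product: 21 4-[(5R)-5-(2-hydroxyethyl)-5-methyl-2-(propan-2-yl)cyclopent-1-en-1-yl]butan-1-ol
Conditions: TBAF, THF, rt
Reagents that add atoms: none
Why: Fluoride-driven desilylation cleaves both the TBS and the TIPS ether through the strong Si–F bond, and the hydrocarbon core has no fluoride-sensitive group.

Step 14
Reactants: 21 4-[(5R)-5-(2-hydroxyethyl)-5-methyl-2-(propan-2-yl)cyclopent-1-en-1-yl]butan-1-ol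
Product: 22 4-[(5R)-5-methyl-5-(2-oxoethyl)-2-(propan-2-yl)cyclopent-1-en-1-yl]butanal
Conditions: DMP (3 equiv), NaHCO3, CH2Cl2, 0 °C → rt
Reagents that add atoms: none
Why: Double Dess–Martin oxidation of the two primary alcohols gives the dialdehyde under buffered conditions in which neither over-oxidation nor premature aldol reaction is expected.

Step 15
Reactants: 22 4-[(5R)-5-methyl-5-(2-oxoethyl)-2-(propan-2-yl)cyclopent-1-en-1-yl]butanal
Product: 24 (8aR)-8a-methyl-3-(propan-2-yl)-1,2,4,5,8,8a-hexahydroazulene-6-carbaldehyde, via aldol adduct 23 (not isolated)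
Conditions: Bn2NH·CF3CO2H (0.2 equiv), toluene, 50 °C
Reagents that add atoms: none
Why: Intramolecular aldol condensation under secondary ammonium salt (enamine) catalysis, in which the enamine of the unhindered C14 aldehyde attacks the C9 aldehyde to form C8–C9 and ring B, and loss of water from 23 gives the conjugated enal, whereas the competing enamine of the C9 aldehyde would have to bond through C10 next to the quaternary C1 and should be slower.

Step 16
Reactants: 24 (8aR)-8a-methyl-3-(propan-2-yl)-1,2,4,5,8,8a-hexahydroazulene-6-carbaldehyde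
Product: 25 [(8aR)-8a-methyl-3-(propan-2-yl)-1,2,4,5,8,8a-hexahydroazulen-6-yl]methanol
Conditions: NaBH4, CeCl3·7H2O, MeOH, 0 °C
Reagents that add atoms: none
Why: Luche reduction gives clean 1,2-reduction of the enal to the primary allylic alcohol, and the isolated tetrasubstituted alkene is inert.

Step 17
Reactants: 25 [(8aR)-8a-methyl-3-(propan-2-yl)-1,2,4,5,8,8a-hexahydroazulen-6-yl]methanol; 26 vanillic acid (4-hydroxy-3-methoxybenzoic acid)
Product: 27 [(8aR)-8a-methyl-3-(propan-2-yl)-1,2,4,5,8,8a-hexahydroazulen-6-yl]methyl 4-hydroxy-3-methoxybenzoate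
Conditions: PPh3, DIAD, THF, 0 °C → rt
Reagents that add atoms: none
Why: Mitsunobu esterification, in which the carboxylic acid of vanillic acid is far more acidic than its phenol and therefore is the pronucleophile that displaces the primary allylic oxyphosphonium by SN2, should give the ester without phenol protection and without allylic transposition.

## Compound list

1 | butane-1,4-diol | OCCCCO | starting material
2 | 4-(triisopropylsilyloxy)butan-1-ol | OCCCCO[Si](C(C)C)(C(C)C)C(C)C | intermediate
3 | 4-(triisopropylsilyloxy)butanal | O=CCCCO[Si](C(C)C)(C(C)C)C(C)C | intermediate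
4 | cyclopentane-1,3-dione | O=C1CCC(=O)C1 | starting material
5 | 2-[4-(triisopropylsilyloxy)butylidene]cyclopentane-1,3-dione | O=C1CCC(=O)C1=CCCCO[Si](C(C)C)(C(C)C)C(C)C | intermediate (not isolated)
6 | 2-[4-(triisopropylsilyloxy)butyl]cyclopentane-1,3-dione | O=C1CCC(=O)C1CCCCO[Si](C(C)C)(C(C)C)C(C)C | intermediate
7 | 3-methoxy-2-[4-(triisopropylsilyloxy)butyl]cyclopent-2-en-1-one | COC1=C(CCCCO[Si](C(C)C)(C(C)C)C(C)C)C(=O)CC1 | intermediate
8 | tert-butyl acetate | CC(=O)OC(C)(C)C | starting material
9 | lithium enolate of tert-butyl acetate (lithium 1-tert-butoxyethen-1-olate) | C=C(O[Li])OC(C)(C)C | intermediate (not isolated)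
10 | lithium alkoxide of tert-butyl 2-{1-hydroxy-3-methoxy-2-[4-(triisopropylsilyloxy)butyl]cyclopent-2-en-1-yl}acetate (racemic) | COC1=C(CCCCO[Si](C(C)C)(C(C)C)C(C)C)C(O[Li])(CC(=O)OC(C)(C)C)CC1 | intermediate (not isolated)
11 | tert-butyl 2-{3-oxo-2-[4-(triisopropylsilyloxy)butyl]cyclopent-1-en-1-yl}acetate | CC(C)(C)OC(=O)CC1=C(CCCCO[Si](C(C)C)(C(C)C)C(C)C)C(=O)CC1 | intermediate
12 | tert-butyl 2-{(3S)-3-hydroxy-2-[4-(triisopropylsilyloxy)butyl]cyclopent-1-en-1-yl}acetate | O[C@H]1CCC(CC(=O)OC(C)(C)C)=C1CCCCO[Si](C(C)C)(C(C)C)C(C)C | intermediate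
13 | (1S)-3-(2-hydroxyethyl)-2-[4-(triisopropylsilyloxy)butyl]cyclopent-2-en-1-ol | O[C@H]1CCC(CCO)=C1CCCCO[Si](C(C)C)(C(C)C)C(C)C | intermediate
14 | (1S)-3-[2-(tert-butyldimethylsilyloxy)ethyl]-2-[4-(triisopropylsilyloxy)butyl]cyclopent-2-en-1-ol | O[C@H]1CCC(CCO[Si](C)(C)C(C)(C)C)=C1CCCCO[Si](C(C)C)(C(C)C)C(C)C | intermediate (key-step precursor)
15 | ethylzinc alkoxide of 14 | CC[Zn]O[C@H]1CCC(CCO[Si](C)(C)C(C)(C)C)=C1CCCCO[Si](C(C)C)(C(C)C)C(C)C | intermediate (not isolated)
16 | (1R,2S,5S)-5-[2-(tert-butyldimethylsilyloxy)ethyl]-1-[4-(triisopropylsilyloxy)butyl]bicyclo[3.1.0]hexan-2-ol (C6 methylene cis to the hydroxyl) | O[C@H]1CC[C@@]2(CCO[Si](C)(C)C(C)(C)C)C[C@@]12CCCCO[Si](C(C)C)(C(C)C)C(C)C | intermediate (key-step product)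
17 | (1R,5S)-5-[2-(tert-butyldimethylsilyloxy)ethyl]-1-[4-(triisopropylsilyloxy)butyl]bicyclo[3.1.0]hexan-2-one | O=C1CC[C@@]2(CCO[Si](C)(C)C(C)(C)C)C[C@@]12CCCCO[Si](C(C)C)(C(C)C)C(C)C | intermediate
18 | lithium (3R)-3-[2-(tert-butyldimethylsilyloxy)ethyl]-3-methyl-2-[4-(triisopropylsilyloxy)butyl]cyclopent-1-en-1-olate | [Li]OC1=C(CCCCO[Si](C(C)C)(C(C)C)C(C)C)[C@@](C)(CCO[Si](C)(C)C(C)(C)C)CC1 | intermediate (not isolated)
19 | (3R)-3-[2-(tert-butyldimethylsilyloxy)ethyl]-3-methyl-2-[4-(triisopropylsilyloxy)butyl]cyclopent-1-en-1-yl trifluoromethanesulfonate | O=S(=O)(OC1=C(CCCCO[Si](C(C)C)(C(C)C)C(C)C)[C@@](C)(CCO[Si](C)(C)C(C)(C)C)CC1)C(F)(F)F | intermediate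
20 | tert-butyl(dimethyl){2-[(1R)-1-methyl-3-(propan-2-yl)-2-[4-(triisopropylsilyloxy)butyl]cyclopent-2-en-1-yl]ethoxy}silane | CC(C)C1=C(CCCCO[Si](C(C)C)(C(C)C)C(C)C)[C@@](C)(CCO[Si](C)(C)C(C)(C)C)CC1 | intermediate
21 | 4-[(5R)-5-(2-hydroxyethyl)-5-methyl-2-(propan-2-yl)cyclopent-1-en-1-yl]butan-1-ol | CC(C)C1=C(CCCCO)[C@@](C)(CCO)CC1 | intermediate
22 | 4-[(5R)-5-methyl-5-(2-oxoethyl)-2-(propan-2-yl)cyclopent-1-en-1-yl]butanal | CC(C)C1=C(CCCC=O)[C@@](C)(CC=O)CC1 | intermediate
23 | (8aR)-7-hydroxy-8a-methyl-3-(propan-2-yl)-1,2,4,5,6,7,8,8a-octahydroazulene-6-carbaldehyde (mixture at C6 and C7) | O=CC1CCC2=C(C(C)C)CC[C@]2(C)CC1O | intermediate (not isolated)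
24 | (8aR)-8a-methyl-3-(propan-2-yl)-1,2,4,5,8,8a-hexahydroazulene-6-carbaldehyde | O=CC1=CC[C@@]2(C)CCC(C(C)C)=C2CC1 | intermediate
25 | [(8aR)-8a-methyl-3-(propan-2-yl)-1,2,4,5,8,8a-hexahydroazulen-6-yl]methanol | OCC1=CC[C@@]2(C)CCC(C(C)C)=C2CC1 | intermediate
26 | vanillic acid (4-hydroxy-3-methoxybenzoic acid) | COc1cc(C(=O)O)ccc1O | starting material
27 | [(8aR)-8a-methyl-3-(propan-2-yl)-1,2,4,5,8,8a-hexahydroazulen-6-yl]methyl 4-hydroxy-3-methoxybenzoate | COc1cc(C(=O)OCC2=CC[C@@]3(C)CCC(C(C)C)=C3CC2)ccc1O | target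

## Step count and risks

Total step count: 17. Longest linear sequence: 17 steps (1 → 27); compounds 4, 8 and 26 enter as purchased materials.

The three steps most likely to fail, most doubtful first:

**Step 12 (isopropyl coupling).** Transmetalation and reductive elimination at the hindered, fully substituted alkenylpalladium may be slow enough for β-hydride elimination and re-insertion to compete. The secondary alkyl group would then isomerise to n-propyl, or be lost as propene with reduction of the triflate. The fallback sets out from 19 and avoids an sp3 partner altogether. Suzuki–Miyaura coupling of 19 with isopropenylboronic acid pinacol ester (Pd(dppf)Cl2, K3PO4, dioxane/H2O, 80 °C) should give tert-butyl(dimethyl){2-[(1R)-1-methyl-3-(prop-1-en-2-yl)-2-[4-(triisopropylsilyloxy)butyl]cyclopent-2-en-1-yl]ethoxy}silane F1. Hydrogenation of its 1,1-disubstituted alkene with H2 (1 atm) over RhCl(PPh3)3 in benzene, a catalyst that leaves tetrasubstituted alkenes alone, comes back to the route at 20.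

**Step 15 (aldol ring closure).** The enamine of the C9 aldehyde may compete and bond through C10 to C14, which would close a seven-membered ring with the formyl group on the wrong carbon; the dialdehyde may also oligomerise. The fallback sets out from 20, uses the two different silyl groups, and closes C8=C9 by ring-closing metathesis, which has no regiochemical choice.
- HF·pyridine in THF/pyridine at 0 °C should remove only the primary TBS group, giving 2-{(1R)-1-methyl-3-(propan-2-yl)-2-[4-(triisopropylsilyloxy)butyl]cyclopent-2-en-1-yl}ethan-1-ol F2.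
- Dess–Martin oxidation gives 2-{(1R)-1-methyl-3-(propan-2-yl)-2-[4-(triisopropylsilyloxy)butyl]cyclopent-2-en-1-yl}acetaldehyde F3.
- Wittig methylenation (Ph3PCH3Br, KOt-Bu, THF) gives triisopropyl{4-[(5R)-5-methyl-2-(propan-2-yl)-5-(prop-2-en-1-yl)cyclopent-1-en-1-yl]butoxy}silane F4.
- TBAF in THF frees 4-[(5R)-5-methyl-2-(propan-2-yl)-5-(prop-2-en-1-yl)cyclopent-1-en-1-yl]butan-1-ol F5.
- Dess–Martin oxidation gives 4-[(5R)-5-methyl-2-(propan-2-yl)-5-(prop-2-en-1-yl)cyclopent-1-en-1-yl]butanal F6.
- α-Methylenation with aqueous formaldehyde, pyrrolidine and propionic acid in i-PrOH at 45 °C gives 2-methylidene-4-[(5R)-5-methyl-2-(propan-2-yl)-5-(prop-2-en-1-yl)cyclopent-1-en-1-yl]butanal F7.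
- Luche reduction (NaBH4, CeCl3·7H2O, MeOH) gives 2-methylidene-4-[(5R)-5-methyl-2-(propan-2-yl)-5-(prop-2-en-1-yl)cyclopent-1-en-1-yl]butan-1-ol F8.
- Ring-closing metathesis with the second-generation Grubbs catalyst in CH2Cl2 at 40 °C joins C8 and C9 with loss of ethene; the tetrasubstituted C4=C5 alkene cannot take part. This comes back to the route at 25.

**Step 9 (key cyclopropanation).** Methylene transfer to the tetrasubstituted alkene may be too slow, so that the carbenoid decays and the zinc iodide that builds up ionises the allylic or cyclopropyl carbinol before the ring is closed. The fallback sets out from 11 and replaces the directed zinc carbenoid by free dichlorocarbene, which adds readily to tetrasubstituted alkenes under steric control. Because that addition occurs anti to the C4 oxygen, the enantiomeric carbinol is used.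
- Reduction of 11 with the (S)-oxazaborolidine and BH3·SMe2 gives tert-butyl 2-{(3R)-3-hydroxy-2-[4-(triisopropylsilyloxy)butyl]cyclopent-1-en-1-yl}acetate F9.
- LiAlH4 gives (1R)-3-(2-hydroxyethyl)-2-[4-(triisopropylsilyloxy)butyl]cyclopent-2-en-1-ol F10.
- TBSCl and imidazole give (1R)-3-[2-(tert-butyldimethylsilyloxy)ethyl]-2-[4-(triisopropylsilyloxy)butyl]cyclopent-2-en-1-ol F11.
- NaH, BnBr and Bu4NI in THF give its benzyl ether, {[(1R)-3-[2-(tert-butyldimethylsilyloxy)ethyl]-2-[4-(triisopropylsilyloxy)butyl]cyclopent-2-en-1-yl]oxymethyl}benzene F12.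
- Dichlorocarbene (CHCl3, 50% aq NaOH, BnEt3NCl) should add to the face opposite the benzyloxy group, giving (1R,2R,5S)-2-(benzyloxy)-6,6-dichloro-5-[2-(tert-butyldimethylsilyloxy)ethyl]-1-[4-(triisopropylsilyloxy)butyl]bicyclo[3.1.0]hexane F13.
- Na in NH3/THF with t-BuOH at −78 °C removes both chlorines and the benzyl group, giving (1R,2R,5S)-5-[2-(tert-butyldimethylsilyloxy)ethyl]-1-[4-(triisopropylsilyloxy)butyl]bicyclo[3.1.0]hexan-2-ol F14, the C2 epimer of 16.
- Dess–Martin oxidation removes the C2 stereocentre and comes back to the route at 17.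

Further compounds
F1 | step 12 | tert-butyl(dimethyl){2-[(1R)-1-methyl-3-(prop-1-en-2-yl)-2-[4-(triisopropylsilyloxy)butyl]cyclopent-2-en-1-yl]ethoxy}silane | C=C(C)C1=C(CCCCO[Si](C(C)C)(C(C)C)C(C)C)[C@@](C)(CCO[Si](C)(C)C(C)(C)C)CC1
F2 | step 15 | 2-{(1R)-1-methyl-3-(propan-2-yl)-2-[4-(triisopropylsilyloxy)butyl]cyclopent-2-en-1-yl}ethan-1-ol | CC(C)C1=C(CCCCO[Si](C(C)C)(C(C)C)C(C)C)[C@@](C)(CCO)CC1
F3 | step 15 | 2-{(1R)-1-methyl-3-(propan-2-yl)-2-[4-(triisopropylsilyloxy)butyl]cyclopent-2-en-1-yl}acetaldehyde | CC(C)C1=C(CCCCO[Si](C(C)C)(C(C)C)C(C)C)[C@@](C)(CC=O)CC1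
F4 | step 15 | triisopropyl{4-[(5R)-5-methyl-2-(propan-2-yl)-5-(prop-2-en-1-yl)cyclopent-1-en-1-yl]butoxy}silane | CC(C)C1=C(CCCCO[Si](C(C)C)(C(C)C)C(C)C)[C@@](C)(CC=C)CC1
F5 | step 15 | 4-[(5R)-5-methyl-2-(propan-2-yl)-5-(prop-2-en-1-yl)cyclopent-1-en-1-yl]butan-1-ol | CC(C)C1=C(CCCCO)[C@@](C)(CC=C)CC1
F6 | step 15 | 4-[(5R)-5-methyl-2-(propan-2-yl)-5-(prop-2-en-1-yl)cyclopent-1-en-1-yl]butanal | CC(C)C1=C(CCCC=O)[C@@](C)(CC=C)CC1
F7 | step 15 | 2-methylidene-4-[(5R)-5-methyl-2-(propan-2-yl)-5-(prop-2-en-1-yl)cyclopent-1-en-1-yl]butanal | CC(C)C1=C(CCC(=C)C=O)[C@@](C)(CC=C)CC1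
F8 | step 15 | 2-methylidene-4-[(5R)-5-methyl-2-(propan-2-yl)-5-(prop-2-en-1-yl)cyclopent-1-en-1-yl]butan-1-ol | CC(C)C1=C(CCC(=C)CO)[C@@](C)(CC=C)CC1
F9 | step 9 | tert-butyl 2-{(3R)-3-hydroxy-2-[4-(triisopropylsilyloxy)butyl]cyclopent-1-en-1-yl}acetate | O[C@@H]1CCC(CC(=O)OC(C)(C)C)=C1CCCCO[Si](C(C)C)(C(C)C)C(C)C
F10 | step 9 | (1R)-3-(2-hydroxyethyl)-2-[4-(triisopropylsilyloxy)butyl]cyclopent-2-en-1-ol | O[C@@H]1CCC(CCO)=C1CCCCO[Si](C(C)C)(C(C)C)C(C)C
F11 | step 9 | (1R)-3-[2-(tert-butyldimethylsilyloxy)ethyl]-2-[4-(triisopropylsilyloxy)butyl]cyclopent-2-en-1-ol | O[C@@H]1CCC(CCO[Si](C)(C)C(C)(C)C)=C1CCCCO[Si](C(C)C)(C(C)C)C(C)C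
F12 | step 9 | {[(1R)-3-[2-(tert-butyldimethylsilyloxy)ethyl]-2-[4-(triisopropylsilyloxy)butyl]cyclopent-2-en-1-yl]oxymethyl}benzene | C(c1ccccc1)O[C@@H]1CCC(CCO[Si](C)(C)C(C)(C)C)=C1CCCCO[Si](C(C)C)(C(C)C)C(C)C
F13 | step 9 | (1R,2R,5S)-2-(benzyloxy)-6,6-dichloro-5-[2-(tert-butyldimethylsilyloxy)ethyl]-1-[4-(triisopropylsilyloxy)butyl]bicyclo[3.1.0]hexane | C(c1ccccc1)O[C@@H]1CC[C@@]2(CCO[Si](C)(C)C(C)(C)C)C(Cl)(Cl)[C@@]12CCCCO[Si](C(C)C)(C(C)C)C(C)C
F14 | step 9 | (1R,2R,5S)-5-[2-(tert-butyldimethylsilyloxy)ethyl]-1-[4-(triisopropylsilyloxy)butyl]bicyclo[3.1.0]hexan-2-ol | O[C@@H]1CC[C@@]2(CCO[Si](C)(C)C(C)(C)C)C[C@@]12CCCCO[Si](C(C)C)(C(C)C)C(C)C
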